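The core is numbered as in the name of 21 (ring A: C3a, C4–C7, C7a; ring B: C1, C2, C3, C3a, C7a). Everything rests on cutting ring B at C2=C3 and C1–C7a: the ethyl-bearing alkene carbon C3 is a former ketone carbon, and C1, C2 and the C1 methyl are crotonaldehyde, whose formyl carbon leaves as CO2. One carbene-catalysed homoenolate annulation of crotonaldehyde onto the 2-propanoylcyclohexa-1,3-diene 17 thus closes ring B, sets C1, C3a and C7a and keeps the C6=C7 alkene. Dienone 17, carrying both quaternary centres, comes from a lactate-tethered intramolecular Diels–Alder reaction whose three-atom tether is then cut and eliminated.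

Key step: step 11

Assumption: acid 10 is taken as a catalogue compound, and the facial sense assigned to the lactate methyl group in step 8 rests on a transition-state model; the enantiomeric lactate would be taken if the opposite sense were met.

Step 1
Reactants: 1 1,1-diethoxybutane
Product: 3 2-ethylpropanedial, via aminoacrolein 2 (not isolated)
Conditions: POCl3, DMF, 0 → 70 °C; aq. NaOH, 70 °C; then aq. HCl to pH 3
Reagents that add atoms: N,N-dimethylformamide, CN(C)C=O; water, O
Why: Vilsmeier–Haack formylation of the enol ether that the acetal forms in situ gives the vinylogous formamide 2 (one carbon from DMF), which aqueous base hydrolyses to the enolate of the 2-substituted malonaldehyde, a standard two-stage route to alkylmalonaldehydes that creates no stereocentre.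

Step 2
Reactants: 3 2-ethylpropanedial; 4 methyl (2R)-2-hydroxypropanoate
Product: 5 methyl (2S)-2-{[(1E)-2-formylbut-1-en-1-yl]oxy}propanoate
Conditions: PPh3, DIAD, THF, 0 °C → rt
Reagents that add atoms: none
Why: Mitsunobu etherification with the malonaldehyde enol (pKa about 5) as the acidic partner alkylates oxygen with SN2 inversion at the lactate carbon, which sets the (S) centre, and the push–pull enol ether should settle in the E geometry.

Step 3
Reactants: 6 diethyl [(2E)-3-phenylprop-2-en-1-yl]phosphonate
Product: 7 diethyl [(1E)-1-phenylpent-1-en-3-yl]phosphonate (racemic)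
Conditions: LiN(i-Pr)2, THF, −78 °C; EtI, −78 °C → rt
Reagents that add atoms: iodoethane, CCI
Why: Deprotonation gives the phosphonate-stabilised allyl anion, which is alkylated at the α-carbon as is usual for allylphosphonates; the new centre is racemic and becomes sp2 in step 4.

Step 4
Reactants: 5 methyl (2S)-2-{[(1E)-2-formylbut-1-en-1-yl]oxy}propanoate; 7 diethyl [(1E)-1-phenylpent-1-en-3-yl]phosphonate
Product: 8 methyl (2S)-2-{[(1E,3E,5E)-2,4-diethyl-6-phenylhexa-1,3,5-trien-1-yl]oxy}propanoate
Conditions: 7, LiN(SiMe3)2, THF, −78 °C; then 5, −78 °C → rt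
Reagents that add atoms: none
Why: Horner–Wadsworth–Emmons olefination of the aldehyde of 5 with the preformed lithium anion of 7 builds the C3=C4 bond of the triene with the conjugating styryl group trans to the aldehyde-derived chain (the E preference of α-alkylated stabilised phosphonates), the anion being fully formed before 5 is added so that the lactate centre does not meet free base.

Step 5
Reactants: 8 methyl (2S)-2-{[(1E,3E,5E)-2,4-diethyl-6-phenylhexa-1,3,5-trien-1-yl]oxy}propanoate
Product: 9 (2S)-2-{[(1E,3E,5E)-2,4-diethyl-6-phenylhexa-1,3,5-trien-1-yl]oxy}propanal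
Conditions: i-Bu2AlH, CH2Cl2, −78 °C; aq. potassium sodium tartrate
Reagents that add atoms: none
Why: The aluminium hydride at −78 °C stops at the chelated tetrahedral aluminate of the α-alkoxy ester, so that work-up should give the aldehyde without touching the stereocentre or the dienyl ether.

Step 6
Reactants: 10 (2E)-3-iodo-2-methylprop-2-enoic acid
Product: 11 2-(trimethylsilyl)ethyl (2E)-3-iodo-2-methylprop-2-enoate
Conditions: 2-(trimethylsilyl)ethanol, DCC, DMAP (cat.), CH2Cl2, 0 °C → rt
Reagents that add atoms: 2-(trimethylsilyl)ethanol, C[Si](C)(C)CCO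
Why: Steglich esterification installs a carboxyl protecting group that is later removed by fluoride at silicon, far from the hindered quaternary carbon, and leaves the E-iodoalkene untouched.

Step 7
Reactants: 9 (2S)-2-{[(1E,3E,5E)-2,4-diethyl-6-phenylhexa-1,3,5-trien-1-yl]oxy}propanal; 11 2-(trimethylsilyl)ethyl (2E)-3-iodo-2-methylprop-2-enoate
Product: 12 2-(trimethylsilyl)ethyl (2E,5S)-5-{[(1E,3E,5E)-2,4-diethyl-6-phenylhexa-1,3,5-trien-1-yl]oxy}-4-hydroxy-2-methylhex-2-enoate (both C4 epimers)
Conditions: CrCl2, NiCl2 (cat.), DMSO, rt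
Reagents that add atoms: none
Why: Nozaki–Hiyama–Kishi coupling adds the alkenylchromium reagent formed from 11 to the aldehyde with retention of the E geometry and tolerates the ester and the dienyl ether; the new carbinol centre is formed unselectively but is oxidised in step 8.

Step 8
Reactants: 12 2-(trimethylsilyl)ethyl (2E,5S)-5-{[(1E,3E,5E)-2,4-diethyl-6-phenylhexa-1,3,5-trien-1-yl]oxy}-4-hydroxy-2-methylhex-2-enoate
Product: 14 2-(trimethylsilyl)ethyl (2S,3aR,4R,5S,7aS)-5,7-diethyl-2,4-dimethyl-3-oxo-5-[(E)-2-phenylethenyl]-2,3,3a,4,5,7a-hexahydro-1-benzofuran-4-carboxylate, via enone 13 (not isolated)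
Conditions: Dess–Martin periodinane, NaHCO3, CH2Cl2, 0 °C → rt; then toluene, 60 °C
Reagents that add atoms: none
Why: Dess–Martin oxidation turns the enoate into an ester- and ketone-activated E-dienophile that adds to the tethered 1-alkoxydiene in a normal-demand intramolecular Diels–Alder reaction through the ester-endo, ketone-exo transition state (trans ring fusion), so that suprafacial addition to the E,E-diene and the E-dienophile places the C4 methyl and C5 ethyl groups cis, while the lactate-derived methyl group on the tether, which turns away from the methyl-bearing dienophile terminus, selects the diene face and with it the absolute configuration of both quaternary centres (C3a and C7a are temporary, and any minor diastereomer is removed here by chromatography).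

Step 9
Reactants: 14 2-(trimethylsilyl)ethyl (2S,3aR,4R,5S,7aS)-5,7-diethyl-2,4-dimethyl-3-oxo-5-[(E)-2-phenylethenyl]-2,3,3a,4,5,7a-hexahydro-1-benzofuran-4-carboxylate
Product: 15 2-(trimethylsilyl)ethyl (1R,2S,5S,6R)-2,4-diethyl-5-hydroxy-1-methyl-2-[(E)-2-phenylethenyl]-6-propanoylcyclohex-3-ene-1-carboxylate
Conditions: SmI2, THF–MeOH, −78 °C
Reagents that add atoms: none
Why: SmI2 reduces the ketone to a ketyl that expels the α-alkoxy group, so the C–O bond at the former lactate carbon is cut to leave the samarium enolate of the propanoyl group (protonated by methanol) and the free C5 hydroxyl, with all stereocentres untouched.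

Step 10
Reactants: 15 2-(trimethylsilyl)ethyl (1R,2S,5S,6R)-2,4-diethyl-5-hydroxy-1-methyl-2-[(E)-2-phenylethenyl]-6-propanoylcyclohex-3-ene-1-carboxylate
Product: 17 2-(trimethylsilyl)ethyl (1S,6S)-4,6-diethyl-1-methyl-6-[(E)-2-phenylethenyl]-2-propanoylcyclohexa-2,4-diene-1-carboxylate, via mesylate 16 (not isolated)
Conditions: MsCl, Et3N, CH2Cl2, 0 °C; then DBU, rt
Reagents that add atoms: none
Why: Mesylation of the secondary allylic alcohol and E1cB elimination through the ketone enolate should give the fully conjugated dienone, only C6–H being available, which deliberately erases the two temporary stereocentres and keeps the two quaternary ones.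

Step 11
Reactants: 17 2-(trimethylsilyl)ethyl (1S,6S)-4,6-diethyl-1-methyl-6-[(E)-2-phenylethenyl]-2-propanoylcyclohexa-2,4-diene-1-carboxylate; 18 (2E)-but-2-enal
Product: 20 2-(trimethylsilyl)ethyl (1R,3aR,4R,5S,7aS)-3,5,7-triethyl-1,4-dimethyl-5-[(E)-2-phenylethenyl]-3a,4,5,7a-tetrahydro-1H-indene-4-carboxylate, via β-lactone 19 (not isolated)
Conditions: 1,3-bis(2,4,6-trimethylphenyl)imidazolium chloride (20 mol%), DBU (25 mol%), THF, rt, 18 (3 equiv) added slowly; then toluene, 90 °C
Reagents that add atoms: none
Why: Proposed new method: the carbene converts 18 into its homoenolate, whose β-carbon adds 1,4 to the enone of 17 (C3 of 17, the future C7a) to form C1–C7a; the ketone enolate is then protonated at the future C3a, the acyl azolium enol (α-carbon of 18, future C2) adds to the ketone carbon (future C3), and the alkoxide acylates back to release the carbene and give cis-β-lactone 19, which loses CO2 on warming to leave the C2=C3 alkene. The closest known reaction is the carbene-catalysed homoenolate annulation of enals with chalcones and 4-oxoenoates to cyclopentenes; it has not been shown on an α-branched cyclic dienone with an alkyl ketone, hence the label. Ring B closes by a 5-(enolexo)-exo-trig aldol addition and the transient oxetanone by 4-exo-trig O-acylation, before the retro-[2+2] loss of CO2. C7a should be set by attack on the ring face anti to the pseudoaxial methyl group of the ester-bearing quaternary carbon (the face of the ester and the styryl group), C1 by the Michael transition state that keeps the enal methyl away from the ring ethyl group at C4 of 17 (1,7a-trans, as in the chalcone series), and C3a dynamically: it epimerises through the ketone enol before the aldol step and cyclises from the trans-diequatorial isomer, which gives the trans ring fusion. The step needs 1,4- rather than 1,6-addition, secured by the quaternary C6 of 17 next to the δ-carbon, and cross-annulation rather than enal self-condensation, secured by slow addition of 18.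

Step 12
Reactants: 20 2-(trimethylsilyl)ethyl (1R,3aR,4R,5S,7aS)-3,5,7-triethyl-1,4-dimethyl-5-[(E)-2-phenylethenyl]-3a,4,5,7a-tetrahydro-1H-indene-4-carboxylate
Product: 21 spiculoic acid B, (1R,3aR,4R,5S,7aS)-3,5,7-triethyl-1,4-dimethyl-5-[(E)-2-phenylethenyl]-3a,4,5,7a-tetrahydro-1H-indene-4-carboxylic acid
Conditions: Bu4NF, THF, rt; aq. NH4Cl
Reagents that add atoms: none
Why: Fluoride attacks silicon and the 2-(trimethylsilyl)ethyl ester fragments to ethene, fluorotrimethylsilane and the carboxylate, a deprotection that does not depend on access to the hindered neopentyl carbonyl and leaves alkenes and stereocentres unchanged.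

Compound list
1 | 1,1-diethoxybutane | CCCC(OCC)OCC | starting material
2 | (2E)-3-(dimethylamino)-2-ethylprop-2-enal | CN(C)/C=C(CC)/C=O | intermediate
3 | 2-ethylpropanedial | CCC(C=O)C=O | intermediate
4 | methyl (2R)-2-hydroxypropanoate | COC(=O)[C@@H](C)O | starting material
5 | methyl (2S)-2-{[(1E)-2-formylbut-1-en-1-yl]oxy}propanoate | COC(=O)[C@H](C)O/C=C(CC)/C=O | intermediate
6 | diethyl [(2E)-3-phenylprop-2-en-1-yl]phosphonate | CCOP(=O)(OCC)C/C=C/c1ccccc1 | starting material
7 | diethyl [(1E)-1-phenylpent-1-en-3-yl]phosphonate (racemic) | CCOP(=O)(OCC)C(CC)/C=C/c1ccccc1 | intermediate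
8 | methyl (2S)-2-{[(1E,3E,5E)-2,4-diethyl-6-phenylhexa-1,3,5-trien-1-yl]oxy}propanoate | COC(=O)[C@H](C)O/C=C(CC)/C=C(CC)/C=C/c1ccccc1 | intermediate
9 | (2S)-2-{[(1E,3E,5E)-2,4-diethyl-6-phenylhexa-1,3,5-trien-1-yl]oxy}propanal | O=C[C@H](C)O/C=C(CC)/C=C(CC)/C=C/c1ccccc1 | intermediate
10 | (2E)-3-iodo-2-methylprop-2-enoic acid | OC(=O)/C(C)=C/I | starting material
11 | 2-(trimethylsilyl)ethyl (2E)-3-iodo-2-methylprop-2-enoate | C[Si](C)(C)CCOC(=O)/C(C)=C/I | intermediate
12 | 2-(trimethylsilyl)ethyl (2E,5S)-5-{[(1E,3E,5E)-2,4-diethyl-6-phenylhexa-1,3,5-trien-1-yl]oxy}-4-hydroxy-2-methylhex-2-enoate (both C4 epimers) | C[Si](C)(C)CCOC(=O)/C(C)=C/C(O)[C@H](C)O/C=C(CC)/C=C(CC)/C=C/c1ccccc1 | intermediate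
13 | 2-(trimethylsilyl)ethyl (2E,5S)-5-{[(1E,3E,5E)-2,4-diethyl-6-phenylhexa-1,3,5-trien-1-yl]oxy}-2-methyl-4-oxohex-2-enoate | C[Si](C)(C)CCOC(=O)/C(C)=C/C(=O)[C@H](C)O/C=C(CC)/C=C(CC)/C=C/c1ccccc1 | intermediate
14 | 2-(trimethylsilyl)ethyl (2S,3aR,4R,5S,7aS)-5,7-diethyl-2,4-dimethyl-3-oxo-5-[(E)-2-phenylethenyl]-2,3,3a,4,5,7a-hexahydro-1-benzofuran-4-carboxylate | CCC1=C[C@@](/C=C/c2ccccc2)(CC)[C@](C)(C(=O)OCC[Si](C)(C)C)[C@H]2C(=O)[C@H](C)O[C@H]12 | intermediate
15 | 2-(trimethylsilyl)ethyl (1R,2S,5S,6R)-2,4-diethyl-5-hydroxy-1-methyl-2-[(E)-2-phenylethenyl]-6-propanoylcyclohex-3-ene-1-carboxylate | CCC1=C[C@@](/C=C/c2ccccc2)(CC)[C@](C)(C(=O)OCC[Si](C)(C)C)[C@@H](C(=O)CC)[C@@H]1O | intermediate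
16 | 2-(trimethylsilyl)ethyl (1R,2S,5S,6R)-2,4-diethyl-1-methyl-5-[(methylsulfonyl)oxy]-2-[(E)-2-phenylethenyl]-6-propanoylcyclohex-3-ene-1-carboxylate | CCC1=C[C@@](/C=C/c2ccccc2)(CC)[C@](C)(C(=O)OCC[Si](C)(C)C)[C@@H](C(=O)CC)[C@@H]1OS(C)(=O)=O | intermediate
17 | 2-(trimethylsilyl)ethyl (1S,6S)-4,6-diethyl-1-methyl-6-[(E)-2-phenylethenyl]-2-propanoylcyclohexa-2,4-diene-1-carboxylate | CCC1=C[C@@](/C=C/c2ccccc2)(CC)[C@](C)(C(=O)OCC[Si](C)(C)C)C(C(=O)CC)=C1 | intermediate
18 | (2E)-but-2-enal | C/C=C/C=O | starting material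
19 | tricyclic cis-β-lactone of 20: C2 carboxyl lactonised onto the C3 tertiary oxygen (indene numbering), lactone drawn on the face opposite the C1 methyl group (either lactone face leads to the same alkene) | CCC1=C[C@@](/C=C/c2ccccc2)(CC)[C@](C)(C(=O)OCC[Si](C)(C)C)[C@H]2[C@]3(CC)OC(=O)[C@@H]3[C@@H](C)[C@H]12 | intermediate
20 | 2-(trimethylsilyl)ethyl (1R,3aR,4R,5S,7aS)-3,5,7-triethyl-1,4-dimethyl-5-[(E)-2-phenylethenyl]-3a,4,5,7a-tetrahydro-1H-indene-4-carboxylate | CCC1=C[C@@](/C=C/c2ccccc2)(CC)[C@](C)(C(=O)OCC[Si](C)(C)C)[C@H]2C(CC)=C[C@@H](C)[C@H]12 | intermediate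
21 | spiculoic acid B, (1R,3aR,4R,5S,7aS)-3,5,7-triethyl-1,4-dimethyl-5-[(E)-2-phenylethenyl]-3a,4,5,7a-tetrahydro-1H-indene-4-carboxylic acid | CCC1=C[C@@](/C=C/c2ccccc2)(CC)[C@](C)(C(=O)O)[C@H]2C(CC)=C[C@@H](C)[C@H]12 | target

Total steps: 12. Longest linear sequence: 10 steps (steps 1, 2, 4, 5, 7, 8, 9, 10, 11, 12).

Steps most likely to fail

Step 11 (Proposed new method). The homoenolate may be consumed by self-condensation of the enal before it adds to the hindered α-branched dienone. Facial selectivity at the enone may be poor, or the aldol step may close from the cis isomer at C3a. The fallback sets out from 17 and makes the two ring-B bonds by known reactions in sequence. TiCl4-promoted Hosomi–Sakurai conjugate addition of (E)-but-2-en-1-yl(trimethyl)silane (CH2Cl2, −78 °C) should give the branched 1,4-adduct 2-(trimethylsilyl)ethyl (1R,2S,5S,6S)-5-[(2R)-but-3-en-2-yl]-2,4-diethyl-1-methyl-2-[(E)-2-phenylethenyl]-6-propanoylcyclohex-3-ene-1-carboxylate F1, after equilibration of the ketone α-centre and separation of isomers. Takai–Lombardo methylenation (Zn, CH2Br2, TiCl4, THF), which spares the ester and is not basic, should then give 2-(trimethylsilyl)ethyl (1R,2S,5S,6R)-6-(but-1-en-2-yl)-5-[(2R)-but-3-en-2-yl]-2,4-diethyl-1-methyl-2-[(E)-2-phenylethenyl]cyclohex-3-ene-1-carboxylate F2. Ring-closing metathesis with second-generation Grubbs catalyst RuCl2(=CHPh)(PCy3)(H2IMes) (CH2Cl2, 40 °C) would close the cyclopentene and come back to the route at 20.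

Step 8. Once the ketone is present it may compete with the ester for the endo position, which would invert the C4/C5 relationship. The facial bias of the tether may be weak, and the acid-labile dienyl ether may be cleaved during the oxidation. The fallback sets out from 12 and runs the cycloaddition before the oxidation. Heating 12 (toluene, 2,6-di-tert-butyl-4-methylphenol, 130 °C) engages a dienophile activated only by the E-ester, for which the ester-endo, trans-fused mode is the norm, and should give 2-(trimethylsilyl)ethyl (2S,3RS,3aS,4R,5S,7aS)-5,7-diethyl-3-hydroxy-2,4-dimethyl-5-[(E)-2-phenylethenyl]-2,3,3a,4,5,7a-hexahydro-1-benzofuran-4-carboxylate F3. Dess–Martin oxidation of both carbinol epimers then comes back to the route at 14.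

Step 4. The new trisubstituted alkene may form with poor E/Z control. The phosphonate anion may add to the vinylogous formate in a 1,4 sense and expel the lactate alkoxide, or the lactate centre may epimerise under base. The fallback sets out from 5 and builds the same alkene by stereodefined cross-coupling. Corey–Fuchs dibromo-olefination (CBr4, PPh3, CH2Cl2, 0 °C) should give methyl (2S)-2-{[(1E)-4,4-dibromo-2-ethylbuta-1,3-dien-1-yl]oxy}propanoate F4. Suzuki–Miyaura coupling with (E)-2-phenylethenylboronic acid (Pd(PPh3)4, aq. K3PO4, THF) reacts selectively at the bromine trans to the chain and should give methyl (2S)-2-{[(1E,3Z,5E)-4-bromo-2-ethyl-6-phenylhexa-1,3,5-trien-1-yl]oxy}propanoate F5. Negishi coupling of the remaining bromide with EtZnBr (Pd(P(t-Bu)3)2, THF, rt), with retention, comes back to the route at 8.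

Further compounds
F1 | step 11 | 2-(trimethylsilyl)ethyl (1R,2S,5S,6S)-5-[(2R)-but-3-en-2-yl]-2,4-diethyl-1-methyl-2-[(E)-2-phenylethenyl]-6-propanoylcyclohex-3-ene-1-carboxylate | CCC1=C[C@@](/C=C/c2ccccc2)(CC)[C@](C)(C(=O)OCC[Si](C)(C)C)[C@@H](C(=O)CC)[C@@H]1[C@H](C)C=C
F2 | step 11 | 2-(trimethylsilyl)ethyl (1R,2S,5S,6R)-6-(but-1-en-2-yl)-5-[(2R)-but-3-en-2-yl]-2,4-diethyl-1-methyl-2-[(E)-2-phenylethenyl]cyclohex-3-ene-1-carboxylate | CCC1=C[C@@](/C=C/c2ccccc2)(CC)[C@](C)(C(=O)OCC[Si](C)(C)C)[C@@H](C(=C)CC)[C@@H]1[C@H](C)C=C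
F3 | step 8 | 2-(trimethylsilyl)ethyl (2S,3RS,3aS,4R,5S,7aS)-5,7-diethyl-3-hydroxy-2,4-dimethyl-5-[(E)-2-phenylethenyl]-2,3,3a,4,5,7a-hexahydro-1-benzofuran-4-carboxylate | CCC1=C[C@@](/C=C/c2ccccc2)(CC)[C@](C)(C(=O)OCC[Si](C)(C)C)[C@H]2C(O)[C@H](C)O[C@H]12
F4 | step 4 | methyl (2S)-2-{[(1E)-4,4-dibromo-2-ethylbuta-1,3-dien-1-yl]oxy}propanoate | COC(=O)[C@H](C)O/C=C(CC)/C=C(Br)Br
F5 | step 4 | methyl (2S)-2-{[(1E,3Z,5E)-4-bromo-2-ethyl-6-phenylhexa-1,3,5-trien-1-yl]oxy}propanoate | COC(=O)[C@H](C)O/C=C(CC)/C=C(Br)/C=C/c1ccccc1
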